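**Assumption:** the target SMILES has no stereocentre and no stereogenic double bond. The compound is achiral, so no enantiomer has to be selected. The transient stereo-elements in 4 and 8–10 are erased later in the route.

## Retrosynthetic overview
1. 12 ⇒ 9 + MeOH. The last step makes the ring-A C3–OCH3 bond on a mirror-symmetric 1,3-dione and re-aromatises ring A (−H2), so the two ring-A oxygens never have to be told apart.
2. 9 ⇒ 6 + 7. The C2–CH2Ar bond comes from a reductive Knoevenagel alkylation, which is specific for the carbon between the two oxygens.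
3. 6 ⇒ 4. One hydrogenation pot saturates the C=C, cleaves both OBn groups and reduces the resorcinol to the dihydroresorcinol.
4. 4 ⇒ 1 + 2. A Wittig olefination builds the two-carbon bridge.
5. Ring order: all three six-membered rings are bought as arenes. Only ring A is dearomatised (step 2) and re-formed as an arene (step 4).

## Route

Step 1
Reactants: 1 3,5-bis(benzyloxy)benzaldehyde; 2 (2-hydroxybenzyl)triphenylphosphonium bromide
Product: 4 2-{2-[3,5-bis(benzyloxy)phenyl]ethenyl}phenol (E major, E/Z mixture used as such), via potassium 2-[(triphenyl-λ5-phosphanylidene)methyl]phenolate 3 (not isolated)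
Conditions: 2 (1.1 equiv), KOtBu (2.2 equiv), THF, 0 °C; then 1, 0 °C → rt, 12 h; 1 M HCl quench
Reagents that add atoms: none
Why: Wittig olefination, in which two equivalents of base turn 2 into the phenoxide ylide 3, a semi-stabilised benzylic ylide that adds to the non-enolisable aldehyde 1; the E/Z ratio does not matter because the double bond is saturated in step 2, and no stereocentre is formed.

Step 2
Reactants: 4 2-{2-[3,5-bis(benzyloxy)phenyl]ethenyl}phenol
Product: 6 5-[2-(2-hydroxyphenyl)ethyl]cyclohexane-1,3-dione, via 5-[2-(2-hydroxyphenyl)ethyl]benzene-1,3-diol 5 (not isolated)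
Conditions: H2 (3 bar), 10% Pd/C, THF–iPrOH, rt; then, same pot and catalyst, aq NaOH (1.2 equiv), H2 (20 bar), 50 °C; filter, HCl to pH 2
Reagents that add atoms: none
Why: Heterogeneous catalytic hydrogenation, in which Pd/C first saturates the stilbene and hydrogenolyses both aryl benzyl ethers to 5; after NaOH is added, only the resorcinol ring (through the keto tautomer of its monoanion) takes up one more H2 and stops at the hydrogenation-resistant enolate of 6 (classical resorcinol → dihydroresorcinol reduction), while the simple phenol ring is inert at 50 °C.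

Step 3
Reactants: 6 5-[2-(2-hydroxyphenyl)ethyl]cyclohexane-1,3-dione; 7 4-hydroxybenzaldehyde
Product: 9 2-(4-hydroxybenzyl)-5-[2-(2-hydroxyphenyl)ethyl]cyclohexane-1,3-dione (enolised in solution), via 2-(4-hydroxybenzylidene)-5-[2-(2-hydroxyphenyl)ethyl]cyclohexane-1,3-dione 8 (not isolated)
Conditions: Hantzsch ester (diethyl 1,4-dihydro-2,6-dimethylpyridine-3,5-dicarboxylate, 1.05 equiv), L-proline (10 mol%), EtOH, 25 °C, 12 h; product taken into aq NaHCO3, re-acidified
Reagents that add atoms: none
Why: Organocatalytic three-component reductive alkylation (Knoevenagel condensation, then Hantzsch-ester transfer hydrogenation), in which fast conjugate hydride delivery to alkylidene 8 outruns addition of a second dione and places the benzyl group only on C2; free phenols are tolerated, and no lasting stereocentre arises because 9 tautomerises rapidly.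

Step 4
Reactants: 9 2-(4-hydroxybenzyl)-5-[2-(2-hydroxyphenyl)ethyl]cyclohexane-1,3-dione
Product: 12 2-(4-hydroxybenzyl)-5-[2-(2-hydroxyphenyl)ethyl]-3-methoxyphenol (target), via rac-2-(4-hydroxybenzyl)-5-[2-(2-hydroxyphenyl)ethyl]-3-methoxycyclohex-2-en-1-one 10 (not isolated), via 2-(4-hydroxybenzyl)-5-[2-(2-hydroxyphenyl)ethyl]-3-methoxycyclohexa-2,5-dien-1-one 11 (not isolated)
Conditions: TsOH·H2O (20 mol%), MeOH, 3 Å MS, 60 °C, 3 h; then, same flask, dilute with DMSO (3 vol), Pd(TFA)2 (5 mol%), 2-(dimethylamino)pyridine (10 mol%), O2 (1 atm), closed vessel, 80 °C, 24 h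
Reagents that add atoms: methanol, CO
Why: Proposed new method: a condensative aerobic dehydrogenation in which TsOH first lets MeOH add to C3 of the vinylogous acid 9 and expel water, forming the C3–OCH3 bond (only the pKa ≈ 5 enol is etherified, not the phenols, and the mirror-symmetric dione can give only one enol ether, 10); the same acid then acts as co-catalyst for electrophilic palladation of the dienol tautomer of 10 at C6 (or C4), syn β-hydride elimination of the C5–H gives dienone 11, which tautomerises irreversibly to the arene while O2 re-oxidises Pd(0), and a second O-methylation is impossible once the ring is a phenol; the closest known reaction types are the Pd(II)/O2 dehydrogenation of cyclohexenones to phenols and the oxidative aryl-ether synthesis from cyclohexenones and alcohols, neither of which, to my knowledge, has been shown for 2-alkyl-3-alkoxyenones formed in situ from 1,3-diones that carry free phenols.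

## Compound list
1 | 3,5-bis(benzyloxy)benzaldehyde | O=Cc1cc(OCc2ccccc2)cc(OCc2ccccc2)c1 | starting material
2 | (2-hydroxybenzyl)triphenylphosphonium bromide | Oc1ccccc1C[P+](c1ccccc1)(c1ccccc1)c1ccccc1.[Br-] | starting material
3 | potassium 2-[(triphenyl-λ5-phosphanylidene)methyl]phenolate | [K+].[O-]c1ccccc1C=P(c1ccccc1)(c1ccccc1)c1ccccc1 | intermediate (not isolated)
4 | 2-{(E)-2-[3,5-bis(benzyloxy)phenyl]ethenyl}phenol (E drawn, E/Z mixture used) | Oc1ccccc1/C=C/c1cc(OCc2ccccc2)cc(OCc2ccccc2)c1 | intermediate
5 | 5-[2-(2-hydroxyphenyl)ethyl]benzene-1,3-diol | Oc1cc(O)cc(CCc2ccccc2O)c1 | intermediate (not isolated)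
6 | 5-[2-(2-hydroxyphenyl)ethyl]cyclohexane-1,3-dione | O=C1CC(=O)CC(CCc2ccccc2O)C1 | intermediate
7 | 4-hydroxybenzaldehyde | O=Cc1ccc(O)cc1 | starting material
8 | 2-(4-hydroxybenzylidene)-5-[2-(2-hydroxyphenyl)ethyl]cyclohexane-1,3-dione (racemic) | O=C1CC(CCc2ccccc2O)CC(=O)C1=Cc1ccc(O)cc1 | intermediate (not isolated)
9 | 2-(4-hydroxybenzyl)-5-[2-(2-hydroxyphenyl)ethyl]cyclohexane-1,3-dione (diketo form drawn) | O=C1CC(CCc2ccccc2O)CC(=O)C1Cc1ccc(O)cc1 | intermediate
10 | rac-2-(4-hydroxybenzyl)-5-[2-(2-hydroxyphenyl)ethyl]-3-methoxycyclohex-2-en-1-one | COC1=C(Cc2ccc(O)cc2)C(=O)CC(CCc2ccccc2O)C1 | intermediate (not isolated)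
11 | 2-(4-hydroxybenzyl)-5-[2-(2-hydroxyphenyl)ethyl]-3-methoxycyclohexa-2,5-dien-1-one | COC1=C(Cc2ccc(O)cc2)C(=O)C=C(CCc2ccccc2O)C1 | intermediate (not isolated)
12 | 2-(4-hydroxybenzyl)-5-[2-(2-hydroxyphenyl)ethyl]-3-methoxyphenol (achiral) | COc1cc(CCc2ccccc2O)cc(O)c1Cc1ccc(O)cc1 | target

## Step count and risks
Total step count: 4. Longest linear sequence: 4 (1/2 → 4 → 6 → 9 → 12).

**Step 4 (the proposed new step) is the most likely to fail.**
- Vinylogous esters enolise reluctantly, so palladation may be slow.
- Water formed from O2 can hydrolyse 10 back to 9, which would then aromatise to the unmethylated resorcinol.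
- A dimethoxydiene could lead to the dimethyl ether.
- MeOH may reduce Pd(II) to Pd black.

The fallback uses known chemistry, sets out from 9 and comes back at 12. Dione 9 is etherified with HC(OMe)3/MeOH and catalytic TsOH, and enol ether 10 is now isolated. Kinetic α′-deprotonation and silylation (LDA 3.3 equiv, THF, −78 °C, then TMSCl 3.6 equiv) give rac-1-methoxy-2-[4-(trimethylsilyloxy)benzyl]-3-(trimethylsilyloxy)-5-{2-[2-(trimethylsilyloxy)phenyl]ethyl}cyclohexa-1,3-diene F1, in which both phenols are masked for the time being. A Saegusa–Ito oxidation (Pd(OAc)2, MeCN, rt) passes through 11. Methanolic HCl work-up then strips the aryl silyl ethers and delivers 12.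

**Step 2 is the second risk.**
- The ring reduction may stall at 5.
- It may run on to the 3-hydroxyketone.
- It may touch the phenol ring.

The fallback replaces hydrogenative dearomatisation by dissolving-metal dearomatisation. It sets out from 2 and comes back at 6. Ylide 3, made from 2 as in step 1, is condensed with commercial 3,5-dimethoxybenzaldehyde to give 2-[(E)-2-(3,5-dimethoxyphenyl)ethenyl]phenol F2. Birch reduction (Li, NH3–THF, t-BuOH, −78 → −33 °C) saturates the stilbene bond and reduces only the dimethoxy ring, because the other ring is shielded as its lithium phenoxide. This gives 2-[2-(3,5-dimethoxycyclohexa-2,5-dien-1-yl)ethyl]phenol F3. Hydrolysis of both enol ethers with 1 M HCl/THF gives 6.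

**Step 1 is the third risk.**
- The phenoxide ylide 3 may be sluggish.
- It may lose PPh3 to give an o-quinone methide.

The fallback changes the bond construction from Wittig to Heck. It sets out from 1 and comes back at 4. Methylenation of 1 (methyltriphenylphosphonium bromide, KOtBu, THF) gives 1,3-bis(benzyloxy)-5-ethenylbenzene F4. A Mizoroki–Heck coupling with 2-iodophenol (Pd(OAc)2, P(o-tol)3, Et3N, DMF, 90 °C) gives (E)-4.

Further compounds
F1 | step 4 | rac-1-methoxy-2-[4-(trimethylsilyloxy)benzyl]-3-(trimethylsilyloxy)-5-{2-[2-(trimethylsilyloxy)phenyl]ethyl}cyclohexa-1,3-diene | COC1=C(Cc2ccc(O[Si](C)(C)C)cc2)C(O[Si](C)(C)C)=CC(CCc2ccccc2O[Si](C)(C)C)C1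
F2 | step 2 | 2-[(E)-2-(3,5-dimethoxyphenyl)ethenyl]phenol | COc1cc(OC)cc(/C=C/c2ccccc2O)c1
F3 | step 2 | 2-[2-(3,5-dimethoxycyclohexa-2,5-dien-1-yl)ethyl]phenol | COC1=CC(CCc2ccccc2O)C=C(OC)C1
F4 | step 1 | 1,3-bis(benzyloxy)-5-ethenylbenzene | C=Cc1cc(OCc2ccccc2)cc(OCc2ccccc2)c1
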